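**Retrosynthetic overview**

1. The strategy rests on the CH2CH2 bridge. It joins ring A carbon C5, flanked by the 4-hydroxybenzyl groups on C4 and C6, to ring B carbon C1', which has the 4-hydroxybenzyl group of C6' as its neighbour. Both aryl carbons are crowded, so the bridge is brought in as a linear alkyne.
2. The bridge comes from diarylalkyne 16 by hydrogenation, which also removes all five benzyl ethers. Alkyne 16 comes from ring-A iodide 7, propiolic acid 14 and ring-B bromide 13 in one pot: C5–C(sp) by Sonogashira coupling, then C(sp)–C1' by decarboxylative coupling.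
3. Iodide 7 comes from a twofold Friedel–Crafts benzylation of 1-(benzyloxy)-3-iodo-5-methoxybenzene 3, itself made from 1-iodo-3,5-dimethoxybenzene 1.
4. Bromide 13 comes from 2-bromo-4-hydroxybenzaldehyde 8 by O-benzylation, aryl Grignard addition and ionic deoxygenation.
5. No ring is formed on the route; all arene rings are bought.

Key step: step 7

Remark: the target has no stereogenic element. The only stereocentre on the route is the carbinol carbon of 12, which is made racemic and removed in step 6. Ring numbering used here: ring A C1 (OMe), C2 (H), C3 (OH), C4 and C6 (4-hydroxybenzyl), C5 (bridge); ring B C1' (bridge), C3' (OH), C6' (4-hydroxybenzyl).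

**Route**

Step 1
Reactants: 1 1-iodo-3,5-dimethoxybenzene
Product: 2 3-iodo-5-methoxyphenol
Conditions: BBr3 (1.0 equiv), CH2Cl2, −78 → 0 °C; H2O
Reagents that add atoms: none
Why: Lewis-acid cleavage of one aryl methyl ether, held at the mono stage by limiting BBr3 and low temperature, with the aryl iodide inert and unreacted 1 recoverable.

Step 2
Reactants: 2 3-iodo-5-methoxyphenol
Product: 3 1-(benzyloxy)-3-iodo-5-methoxybenzene
Conditions: BnBr, K2CO3, DMF, rt
Reagents that add atoms: benzyl bromide, BrCc1ccccc1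
Why: Williamson ether synthesis on a phenoxide, with no competing nucleophilic site.

Step 3
Reactants: 3 1-(benzyloxy)-3-iodo-5-methoxybenzene; 4 4-(benzyloxy)benzyl alcohol (2.2 equiv)
Product: 7 1-(benzyloxy)-2,4-bis[4-(benzyloxy)benzyl]-3-iodo-5-methoxybenzene, via para-to-methoxy monobenzyl iodide 5 (not isolated), via para-to-benzyloxy monobenzyl iodide 6 (not isolated)
Conditions: Bi(OTf)3 (5 mol%), CH2Cl2, 0 °C → rt, slow addition of 4
Reagents that add atoms: none
Why: Friedel–Crafts benzylation with a benzylic alcohol, in which the 4-alkoxybenzyl cation should attack the two carbons that are para to one ether oxygen and ortho to the other (both flank the iodine, which sits meta to both oxygens and is thus safe from ipso attack), so that 5 and 6 converge on 7 while the C–H between the two ethers is shielded once both O-alkyl groups are forced to turn toward it.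

Step 4
Reactants: 8 2-bromo-4-hydroxybenzaldehyde
Product: 9 4-(benzyloxy)-2-bromobenzaldehyde
Conditions: BnBr, K2CO3, DMF, rt
Reagents that add atoms: benzyl bromide, BrCc1ccccc1
Why: Williamson ether synthesis of an acidic para-formyl phenol, leaving the aldehyde and the aryl bromide untouched.

Step 5
Reactants: 9 4-(benzyloxy)-2-bromobenzaldehyde; 10 1-(benzyloxy)-4-bromobenzene
Product: 12 rac-[4-(benzyloxy)-2-bromophenyl][4-(benzyloxy)phenyl]methanol, via 4-(benzyloxy)phenylmagnesium bromide 11 (not isolated)
Conditions: 10, Mg, THF, reflux; then 9, THF, 0 °C; aq NH4Cl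
Reagents that add atoms: none
Why: Grignard addition to an aldehyde is much faster at 0 °C than Br/Mg exchange at the ortho bromide, and the new carbinol centre is left racemic because step 6 removes it.

Step 6
Reactants: 12 rac-[4-(benzyloxy)-2-bromophenyl][4-(benzyloxy)phenyl]methanol
Product: 13 4-(benzyloxy)-1-[4-(benzyloxy)benzyl]-2-bromobenzene
Conditions: Et3SiH, TFA, CH2Cl2, 0 °C
Reagents that add atoms: none
Why: Ionic hydrogenation, in which the diarylmethyl cation stabilised by two para-alkoxy groups forms readily in TFA and is trapped by hydride from the silane before the benzyl ethers or the aryl bromide are affected.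

Step 7
Reactants: 7 1-(benzyloxy)-2,4-bis[4-(benzyloxy)benzyl]-3-iodo-5-methoxybenzene; 14 propiolic acid; 13 4-(benzyloxy)-1-[4-(benzyloxy)benzyl]-2-bromobenzene
Product: 16 1-(benzyloxy)-3-({5-(benzyloxy)-2-[4-(benzyloxy)benzyl]phenyl}ethynyl)-2,4-bis[4-(benzyloxy)benzyl]-5-methoxybenzene, via arylpropiolic acid 15 (not isolated)
Conditions: 7, 14 (1.05 equiv), PdCl2(PPh3)2 (5 mol%), dppb (10 mol%), DBU (3 equiv), DMSO, rt → 45 °C until 7 is consumed; then 13 (1.1 equiv), 90 °C
Reagents that add atoms: none
Why: Pd(0) inserts into the C–I bond of 7, the terminal C–H of the propiolate is palladated with base assistance (copper-free Sonogashira) and reductive elimination gives arylpropiolate 15 with its carboxylate intact. On heating with 13, Pd(0) inserts into the C–Br bond, the carboxylate binds Pd(II), CO2 is lost to give an aryl(alkynyl)palladium species, and reductive elimination forms the second aryl–alkyne bond. The closest known reaction type is the one-pot Sonogashira/decarboxylative sp–sp2 coupling of propiolic acid with an aryl iodide and then an aryl bromide to give unsymmetrical diarylalkynes. No ring is closed and no stereocentre is formed. The selectivity needed is hetero-diarylation without symmetrical tolanes; it should follow from the iodide reacting at low temperature while the bromide does not, and from the carboxylate masking the second alkyne terminus until the hotter stage. The slim alkyne should tolerate the two ortho benzyl groups of 7 and the one of 13.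

Step 8
Reactants: 16 1-(benzyloxy)-3-({5-(benzyloxy)-2-[4-(benzyloxy)benzyl]phenyl}ethynyl)-2,4-bis[4-(benzyloxy)benzyl]-5-methoxybenzene
Product: 17 3-{2-[5-hydroxy-2-(4-hydroxybenzyl)phenyl]ethyl}-2,4-bis(4-hydroxybenzyl)-5-methoxyphenol (CNP0147493.0)
Conditions: H2 (1–3 atm), 10% Pd/C, THF/MeOH, rt
Reagents that add atoms: none
Why: Heterogeneous hydrogenation should saturate the diarylalkyne to the CH2CH2 bridge and hydrogenolyse the five aryl benzyl ethers in the same operation, while the methyl ether and the diarylmethane C–C bonds are inert.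

**Compound list**

1 | 1-iodo-3,5-dimethoxybenzene | COc1cc(I)cc(OC)c1 | starting material
2 | 3-iodo-5-methoxyphenol | COc1cc(O)cc(I)c1 | intermediate
3 | 1-(benzyloxy)-3-iodo-5-methoxybenzene | COc1cc(OCc2ccccc2)cc(I)c1 | intermediate
4 | 4-(benzyloxy)benzyl alcohol | OCc1ccc(OCc2ccccc2)cc1 | starting material
5 | 1-(benzyloxy)-2-[4-(benzyloxy)benzyl]-3-iodo-5-methoxybenzene (monobenzyl isomer, benzyl para to OMe; formed in the flask in step 3) | COc1cc(OCc2ccccc2)c(Cc2ccc(OCc3ccccc3)cc2)c(I)c1 | intermediate
6 | 5-(benzyloxy)-2-[4-(benzyloxy)benzyl]-1-iodo-3-methoxybenzene (monobenzyl isomer, benzyl para to OBn; formed in the flask in step 3) | COc1cc(OCc2ccccc2)cc(I)c1Cc1ccc(OCc2ccccc2)cc1 | intermediate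
7 | 1-(benzyloxy)-2,4-bis[4-(benzyloxy)benzyl]-3-iodo-5-methoxybenzene (ring-A iodide) | COc1cc(OCc2ccccc2)c(Cc2ccc(OCc3ccccc3)cc2)c(I)c1Cc1ccc(OCc2ccccc2)cc1 | intermediate
8 | 2-bromo-4-hydroxybenzaldehyde | O=Cc1ccc(O)cc1Br | starting material
9 | 4-(benzyloxy)-2-bromobenzaldehyde | O=Cc1ccc(OCc2ccccc2)cc1Br | intermediate
10 | 1-(benzyloxy)-4-bromobenzene | Brc1ccc(OCc2ccccc2)cc1 | starting material
11 | 4-(benzyloxy)phenylmagnesium bromide (formed in the flask in step 5) | Br[Mg]c1ccc(OCc2ccccc2)cc1 | intermediate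
12 | rac-[4-(benzyloxy)-2-bromophenyl][4-(benzyloxy)phenyl]methanol | OC(c1ccc(OCc2ccccc2)cc1)c1ccc(OCc2ccccc2)cc1Br | intermediate
13 | 4-(benzyloxy)-1-[4-(benzyloxy)benzyl]-2-bromobenzene (ring-B bromide) | Brc1cc(OCc2ccccc2)ccc1Cc1ccc(OCc2ccccc2)cc1 | intermediate
14 | propiolic acid | C#CC(=O)O | starting material
15 | 3-{3-(benzyloxy)-2,6-bis[4-(benzyloxy)benzyl]-5-methoxyphenyl}prop-2-ynoic acid (formed in the flask in step 7, present as its DBU salt) | COc1cc(OCc2ccccc2)c(Cc2ccc(OCc3ccccc3)cc2)c(C#CC(=O)O)c1Cc1ccc(OCc2ccccc2)cc1 | intermediate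
16 | 1-(benzyloxy)-3-({5-(benzyloxy)-2-[4-(benzyloxy)benzyl]phenyl}ethynyl)-2,4-bis[4-(benzyloxy)benzyl]-5-methoxybenzene | COc1cc(OCc2ccccc2)c(Cc2ccc(OCc3ccccc3)cc2)c(C#Cc2cc(OCc3ccccc3)ccc2Cc2ccc(OCc3ccccc3)cc2)c1Cc1ccc(OCc2ccccc2)cc1 | intermediate
17 | 3-{2-[5-hydroxy-2-(4-hydroxybenzyl)phenyl]ethyl}-2,4-bis(4-hydroxybenzyl)-5-methoxyphenol | COc1cc(O)c(Cc2ccc(O)cc2)c(CCc2cc(O)ccc2Cc2ccc(O)cc2)c1Cc1ccc(O)cc1 | target

**Step count**

Total: 8 steps. Longest linear sequence: 5 steps (1 → 2 → 3 → 7 → 16 → 17; the ring-B arm 8 → 9 → 12 → 13 → 16 → 17 is equally long).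

**Steps most likely to fail, with fallbacks**

Step 7. The first coupling at the doubly ortho-substituted iodide may be slow, so that CO2 is lost before the bromide engages; the terminal alkyne thus formed can then react with leftover iodide to give the symmetrical tolane. Oxidative addition to the electron-rich, ortho-substituted bromide may also lag behind protodecarboxylation. The fallback sets out from 7 and comes back at 16, with the two aryl–alkyne bonds formed in separate, individually tunable operations. Sonogashira coupling of 7 with trimethylsilylacetylene (PdCl2(PPh3)2, CuI, Et3N, 60 °C) should give {[3-(benzyloxy)-2,6-bis[4-(benzyloxy)benzyl]-5-methoxyphenyl]ethynyl}trimethylsilane F1. Desilylation with K2CO3 in MeOH/THF should give the terminal alkyne 1-(benzyloxy)-2,4-bis[4-(benzyloxy)benzyl]-3-ethynyl-5-methoxybenzene F2. A second Sonogashira coupling of F2 with bromide 13 (Pd(PPh3)4, CuI, Et3N/DMF, 80 °C) then gives 16.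

Step 3. The second benzylation may lose regiocontrol and attack the carbon between the two ether oxygens. A third benzyl group may also be taken up, or acid may shuffle benzyl groups between oxygen and carbon. The fallback sets out from 1 and comes back at 7, passing through 5; it also bypasses steps 1 and 2. It replaces the benzyl cation by a self-limiting formyl electrophile, one position at a time.
- Vilsmeier–Haack formylation of 1 (POCl3, DMF) should give 2-iodo-4,6-dimethoxybenzaldehyde F3.
- BCl3 (CH2Cl2, −78 → 0 °C) should cleave only the methyl ether ortho to the aldehyde through chelation, giving 2-hydroxy-6-iodo-4-methoxybenzaldehyde F4. This desymmetrises the two oxygens without statistics.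
- O-Benzylation (BnBr, K2CO3, DMF) gives 2-(benzyloxy)-6-iodo-4-methoxybenzaldehyde F5.
- Addition of Grignard reagent 11 at 0 °C gives rac-[2-(benzyloxy)-6-iodo-4-methoxyphenyl][4-(benzyloxy)phenyl]methanol F6, and Et3SiH/TFA reduces it to 5, here isolated.
- A second Vilsmeier–Haack formylation of 5, directed para to the benzyloxy group, should give 4-(benzyloxy)-3-[4-(benzyloxy)benzyl]-2-iodo-6-methoxybenzaldehyde F7.
- Addition of 11 gives rac-{4-(benzyloxy)-3-[4-(benzyloxy)benzyl]-2-iodo-6-methoxyphenyl}[4-(benzyloxy)phenyl]methanol F8, and Et3SiH/TFA reduction gives 7.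

Step 8. Saturation of the hindered bridge may stall at the stilbene stage, or hydrogenolysis may stop short as partly deprotected phenols adsorb on or precipitate over the catalyst. The fallback sets out from 16 and comes back at 17, separating reduction from deprotection. Diimide generated from p-toluenesulfonyl hydrazide and NaOAc in THF/H2O at reflux should reduce only the alkyne, giving 1-(benzyloxy)-3-{2-[5-(benzyloxy)-2-[4-(benzyloxy)benzyl]phenyl]ethyl}-2,4-bis[4-(benzyloxy)benzyl]-5-methoxybenzene F9. BCl3 with pentamethylbenzene as cation scavenger (CH2Cl2, −78 °C) should then remove the five benzyl ethers while the methyl ether survives, giving 17.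

**Further compounds**

F1 | step 7 | {[3-(benzyloxy)-2,6-bis[4-(benzyloxy)benzyl]-5-methoxyphenyl]ethynyl}trimethylsilane | COc1cc(OCc2ccccc2)c(Cc2ccc(OCc3ccccc3)cc2)c(C#C[Si](C)(C)C)c1Cc1ccc(OCc2ccccc2)cc1
F2 | step 7 | 1-(benzyloxy)-2,4-bis[4-(benzyloxy)benzyl]-3-ethynyl-5-methoxybenzene | COc1cc(OCc2ccccc2)c(Cc2ccc(OCc3ccccc3)cc2)c(C#C)c1Cc1ccc(OCc2ccccc2)cc1
F3 | step 3 | 2-iodo-4,6-dimethoxybenzaldehyde | COc1cc(OC)c(C=O)c(I)c1
F4 | step 3 | 2-hydroxy-6-iodo-4-methoxybenzaldehyde | COc1cc(O)c(C=O)c(I)c1
F5 | step 3 | 2-(benzyloxy)-6-iodo-4-methoxybenzaldehyde | COc1cc(OCc2ccccc2)c(C=O)c(I)c1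
F6 | step 3 | rac-[2-(benzyloxy)-6-iodo-4-methoxyphenyl][4-(benzyloxy)phenyl]methanol | COc1cc(OCc2ccccc2)c(C(O)c2ccc(OCc3ccccc3)cc2)c(I)c1
F7 | step 3 | 4-(benzyloxy)-3-[4-(benzyloxy)benzyl]-2-iodo-6-methoxybenzaldehyde | COc1cc(OCc2ccccc2)c(Cc2ccc(OCc3ccccc3)cc2)c(I)c1C=O
F8 | step 3 | rac-{4-(benzyloxy)-3-[4-(benzyloxy)benzyl]-2-iodo-6-methoxyphenyl}[4-(benzyloxy)phenyl]methanol | COc1cc(OCc2ccccc2)c(Cc2ccc(OCc3ccccc3)cc2)c(I)c1C(O)c1ccc(OCc2ccccc2)cc1
F9 | step 8 | 1-(benzyloxy)-3-{2-[5-(benzyloxy)-2-[4-(benzyloxy)benzyl]phenyl]ethyl}-2,4-bis[4-(benzyloxy)benzyl]-5-methoxybenzene | COc1cc(OCc2ccccc2)c(Cc2ccc(OCc3ccccc3)cc2)c(CCc2cc(OCc3ccccc3)ccc2Cc2ccc(OCc3ccccc3)cc2)c1Cc1ccc(OCc2ccccc2)cc1
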